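**Plan**
- Retrosynthesis: a single cut, the benzylic CH2–aryl bond, made after raising the catechol to its o-quinone. The arene then becomes tetrabromo-1,2-benzoquinone with one bromine replaced by carbon.
- Enabling feature: the CH2-bearing ring carbon is para to a phenolic oxygen and every other ring carbon carries Br or O. In the C2-symmetric o-quinone this carbon is one of two equivalent positions (C4/C5), each the β-carbon of a bromo-enone (a vinylogous acyl bromide).
- Forward: the lactam-N–CH2 unit is delivered as a nucleophilic α-amidomethyl radical from 2-(2-oxopyrrolidin-1-yl)acetic acid (CO2H as traceless activating group). It adds at C4 and a bromine atom leaves; dithionite then returns the ring to the catechol in the same flask.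
- Both rings (lactam and carbocycle) are bought, none is built. The target has no stereocentre.

Key step: step 1

Remark: the target is achiral; the labile o-quinone 3 is reduced in the flask in which it forms and is treated as a non-isolated intermediate.

Step 1
Reactants: 1 2-(2-oxopyrrolidin-1-yl)acetic acid; 2 tetrabromo-1,2-benzoquinone (o-bromanil)
Product: 4 1-[(2,3,6-tribromo-4,5-dihydroxyphenyl)methyl]pyrrolidin-2-one, via tribromo-o-quinone 3 (not isolated)
Conditions: AgNO3 (0.3 equiv), K2S2O8 (2 equiv), MeCN/H2O 2:1, 45 °C, 1 (1.5 equiv) added in portions; then aq Na2S2O4, 0 °C to rt, same flask
Reagents that add atoms: none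
Why: Proposed new method: Ag(II), made from Ag(I) and peroxodisulfate, should oxidize acid 1 to CO2 and the nucleophilic primary α-amidomethyl radical, which adds to C4 of 2 (identical with C5 by the C2 axis), the β-carbon of a bromo-enone and the carbon at which N- and O-nucleophiles are known to enter tetrahalo-o-quinones; the adduct is a β-bromo α-keto radical and should expel a bromine atom to restore the o-quinone as 3. The closest known reaction type is the silver/persulfate decarboxylative alkylation of quinones (Jacobsen–Torssell), including its ipso replacement of halogen in 2,3-dihalo-1,4-naphthoquinones, together with the addition/β-bromine-loss sequence of radical vinylations with vinyl bromides; new are the o-quinone acceptor and bromine as the leaving atom. No ring is closed and no stereocentre is formed. The step needs attack at carbon and not at oxygen, at C4 and not at C3, and one substitution only: an O-adduct is an aryloxyl radical that the oxidizing aqueous medium should oxidize and hydrolyse back to 2 at the cost of 1 alone (hence its excess), C4 is the polarity-matched enone terminus, and 3 carries a donor alkyl group where 2 has bromine and should be the poorer radical acceptor. Dithionite then reduces 3, and any quinone methide tautomer of it, to catechol 4 before water can add at the benzylic carbon.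

**Compound list**
1 | 2-(2-oxopyrrolidin-1-yl)acetic acid | O=C1CCCN1CC(=O)O | starting material
2 | 3,4,5,6-tetrabromocyclohexa-3,5-diene-1,2-dione (tetrabromo-1,2-benzoquinone, o-bromanil) | O=C1C(=O)C(Br)=C(Br)C(Br)=C1Br | starting material
3 | 3,4,6-tribromo-5-[(2-oxopyrrolidin-1-yl)methyl]cyclohexa-3,5-diene-1,2-dione | O=C1CCCN1CC1=C(Br)C(=O)C(=O)C(Br)=C1Br | intermediate
4 | 1-[(2,3,6-tribromo-4,5-dihydroxyphenyl)methyl]pyrrolidin-2-one | O=C1CCCN1Cc1c(Br)c(O)c(O)c(Br)c1Br | target

Total step count: 1
Longest linear sequence: 1 step

Steps most likely to fail (the route has a single step, so there is one entry):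

Step 1 (Proposed new method). Several processes could divert it:
- The radical may attack a quinone oxygen, or be oxidized by electron transfer to 2, faster than it adds at C4.
- Water may displace bromide from C4/C5 of 2 during the radical stage.
- Bromide set free may remove the silver catalyst as its insoluble bromide.
- Quinone 3 may tautomerize to a quinone methide and add water at the benzylic carbon before the reductive quench.
- A second radical may replace the C5 bromine of 3.

Fallback (known chemistry; the CH2 carbon is used in its natural N-acyliminium polarity and the bromines are introduced after the C–C bond). It sets out from 1 and returns to the route at 4. Anodic decarboxylative methoxylation of 1 (Hofer–Moest; graphite anode, MeOH, cat. NaOMe, rt) should give 1-(methoxymethyl)pyrrolidin-2-one F1. Treatment of F1 with 1,2-dimethoxybenzene and TfOH in CH2Cl2 (0 °C to rt) should give 1-[(3,4-dimethoxyphenyl)methyl]pyrrolidin-2-one F2 by Tscherniac–Einhorn-type amidoalkylation para to a methoxy group. Exhaustive bromination of F2 (excess Br2, cat. Fe, AcOH, 60 °C) should fill the three free ring positions and give 1-[(2,3,6-tribromo-4,5-dimethoxyphenyl)methyl]pyrrolidin-2-one F3. Cleavage of both methyl ethers of F3 with BBr3 (CH2Cl2, −78 °C to rt) should then give 4.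

**Further compounds**
F1 | step 1 | 1-(methoxymethyl)pyrrolidin-2-one | COCN1CCCC1=O
F2 | step 1 | 1-[(3,4-dimethoxyphenyl)methyl]pyrrolidin-2-one | COc1ccc(CN2CCCC2=O)cc1OC
F3 | step 1 | 1-[(2,3,6-tribromo-4,5-dimethoxyphenyl)methyl]pyrrolidin-2-one | COc1c(OC)c(Br)c(CN2CCCC2=O)c(Br)c1Br
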